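**Retrosynthetic overview**

1. Numbering: ring A (carbocycle) has C1 = quaternary carbon, C2 = carbonyl next to it, C3 = carbon bearing the phenylpropanoic acid chain, C4 = carbon bonded to the pyran oxygen, C5 = carbon bearing the ring-B (dihydropyranone) carbonyl, C6 = enolised carbonyl; ring C = cyclobutane.
2. Feature used: C1 lies between the two ring carbonyl carbons C2 and C6, and C6 sits on C5 of ring B. C6 is therefore introduced as a formyl group on the pyranone and bonded to C1 as an acyl anion adding to the β-carbon of an (E)-enoate (C1–C6 bond, intramolecular Stetter reaction). The CH2CO2Me arm left on C1 becomes the prenyl group.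
3. After ring A: C2 silyl ether to ketone, ester to aldehyde to prenyl, then the C3 side chain by carbene-catalysed annulation with 3-phenylpropynal (lactone ring D across C2–O and C3) and lactone hydrolysis.
4. Before ring A: ring B by 6-endo cyclisation of an ynone from acyl Sonogashira coupling of alkyne 14 (from (−)-α-pinene via pinonic ester, keto acetal, HWE, asymmetric propargylation) with acid chloride 20 (from methyl (R)-3-hydroxybutanoate by Fráter–Seebach methylation); the C5 formyl group by iodination and carbonylation.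
5. Ring order: C (from pinene), B (step 15), A (step 18), D (step 23, opened in step 24).

Key step: step 18

Assumption: (−)-α-pinene of the high-ee commercial grade is used; any minor enantiomer would appear as a diastereomer after step 14 and be removed there.
Assumption: the sense of induction of the chiral catalysts in steps 8, 18 and 23 is assigned by analogy with simple aldehydes and enols; if a catalyst induces the opposite sense, its mirror image is used.
Abbreviation: Cb = (1R,3S)-2,2-dimethyl-3-(prop-1-en-2-yl)cyclobutyl with the two ring substituents cis; Cb-methyl is its CH2 homologue.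

**Route**

Step 1
Reactants: 1 (−)-α-pinene
Product: 2 cis-pinonic acid (2-[(1R,3R)-3-acetyl-2,2-dimethylcyclobutyl]acetic acid)
Conditions: RuCl3·xH2O (2 mol %), NaIO4 (4 equiv), EtOAc/MeCN/H2O, rt
Reagents that add atoms: sodium periodate, [Na+].[O-]I(=O)(=O)=O
Why: RuO4-catalysed oxidative cleavage of the only C=C gives the methyl ketone and the acid; both cyclobutane stereocentres come from pinene and stay cis.

Step 2
Reactants: 2 cis-pinonic acid
Product: 3 methyl 2-[(1R,3R)-3-acetyl-2,2-dimethylcyclobutyl]acetate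
Conditions: MeI, KHCO3, DMF, rt
Reagents that add atoms: iodomethane, CI
Why: SN2 O-alkylation of the carboxylate; the weak base should not epimerise the ring carbon next to the acetyl group.

Step 3
Reactants: 3 methyl cis-pinonate
Product: 4 methyl 2-[(1R,3S)-2,2-dimethyl-3-(prop-1-en-2-yl)cyclobutyl]acetate (methyl Cb-acetate)
Conditions: Ph3PCH3Br, KOtBu (slight deficit), THF, 0 °C to rt
Reagents that add atoms: methyltriphenylphosphonium bromide, C[P+](c1ccccc1)(c1ccccc1)c1ccccc1.[Br-]
Why: Wittig methylenation of the methyl ketone; with no excess base and low temperature the cis ring carbon next to the ketone should keep its configuration and the ester is untouched.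

Step 4
Reactants: 4 methyl Cb-acetate; 5 methyl 2,2-dimethoxyacetate
Product: 7 methyl 2-Cb-4,4-dimethoxy-3-oxobutanoate (both C2 epimers), via ester lithium enolate 6 (not isolated)
Conditions: LDA (2.2 equiv), THF, −78 °C; 5, −78 to −20 °C; AcOH
Reagents that add atoms: methyl 2,2-dimethoxyacetate (5), COC(OC)C(=O)OC
Why: crossed Claisen condensation of the kinetic ester enolate with an ester that does not self-condense; the second equivalent of base holds the product as its enolate, and the new CH centre is removed in step 5.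

Step 5
Reactants: 7 β-keto ester
Product: 8 1-Cb-3,3-dimethoxypropan-2-one
Conditions: LiCl, DMSO/H2O, 130 °C
Reagents that add atoms: none
Why: Krapcho dealkoxycarbonylation (chloride attack on the ester methyl, loss of CO2) under neutral conditions that the acetal and the isopropenyl group tolerate.

Step 6
Reactants: 8 keto acetal; 9 trimethyl phosphonoacetate
Product: 10 methyl (2E)-3-(Cb-methyl)-4,4-dimethoxybut-2-enoate
Conditions: NaH, THF, 0 °C to rt; chromatography
Reagents that add atoms: trimethyl phosphonoacetate (9), COC(=O)CP(=O)(OC)OC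
Why: Horner–Wadsworth–Emmons olefination of the activated α-keto acetal; the (E) isomer (acetal carbon trans to the ester) should predominate and is separated from the (Z) isomer.

Step 7
Reactants: 10 acetal enoate
Product: 11 methyl (2E)-3-(Cb-methyl)-4-oxobut-2-enoate (formyl enoate)
Conditions: TsOH·H2O (cat.), acetone/H2O, rt
Reagents that add atoms: water, O
Why: acid-catalysed acetal hydrolysis; the (E) formyl enoate is the thermodynamic isomer and cannot lactonise, and the mild acid should leave the isopropenyl group alone.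

Step 8
Reactants: 11 formyl enoate; 12 allenylboronic acid pinacol ester
Product: 13 methyl (2E,4S)-3-(Cb-methyl)-4-hydroxyhept-2-en-6-ynoate
Conditions: (S)-TRIP [(S)-3,3′-bis(2,4,6-triisopropylphenyl)-BINOL hydrogen phosphate] (10 mol %), 4 Å MS, toluene, 0 °C
Reagents that add atoms: allenylboronic acid pinacol ester (12), C=C=CB1OC(C)(C)C(C)(C)O1
Why: chiral phosphoric acid-catalysed propargylboration of the aldehyde through a closed six-membered transition state with allenyl-to-propargyl transposition; the catalyst sets C2 of ring A as (S).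

Step 9
Reactants: 13 homopropargylic alcohol
Product: 14 methyl (2E,4S)-4-(tert-butyldimethylsilyloxy)-3-(Cb-methyl)hept-2-en-6-ynoate
Conditions: TBSOTf, 2,6-lutidine, CH2Cl2, −78 to 0 °C
Reagents that add atoms: tert-butyldimethylsilyl triflate, CC(C)(C)[Si](C)(C)OS(=O)(=O)C(F)(F)F
Why: standard silyl ether formation on the hindered secondary alcohol with the silyl triflate and a non-nucleophilic base.

Step 10
Reactants: 15 methyl (R)-3-hydroxybutanoate
Product: 17 methyl (2R,3R)-3-hydroxy-2-methylbutanoate, via dilithium alkoxide enolate 16 (not isolated)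
Conditions: LDA (2.2 equiv), THF, −78 to −20 °C; MeI, DMPU, −78 to −10 °C; AcOH
Reagents that add atoms: iodomethane, CI
Why: Fráter–Seebach alkylation; the chelated dianion is methylated anti to the alkoxide-bearing substituent, giving the anti (2R,3R) ester.

Step 11
Reactants: 17 anti hydroxy ester
Product: 18 (2R,3R)-3-hydroxy-2-methylbutanoic acid
Conditions: LiOH, THF/H2O, 0 °C; then HCl
Reagents that add atoms: lithium hydroxide, [Li+].[OH-]
Why: saponification at low temperature; hydroxide adds to the ester faster than it enolises it, so C2 keeps its configuration.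

Step 12
Reactants: 18 hydroxy acid
Product: 19 triethylsilyl (2R,3R)-2-methyl-3-(triethylsilyloxy)butanoate
Conditions: Et3SiCl (2.3 equiv), imidazole, DMF, 0 °C to rt
Reagents that add atoms: chlorotriethylsilane, CC[Si](Cl)(CC)CC
Why: silylation of hydroxyl and carboxyl groups (silyl ether and silyl ester formation) gives a neutral precursor of the acid chloride.

Step 13
Reactants: 19 bis-silyl compound
Product: 20 (2R,3R)-2-methyl-3-(triethylsilyloxy)butanoyl chloride
Conditions: (COCl)2, DMF (cat.), CH2Cl2, 0 °C to rt; used crude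
Reagents that add atoms: oxalyl chloride, O=C(Cl)C(=O)Cl
Why: Vilsmeier-type conversion of the silyl ester into the acid chloride without free HCl, so the triethylsilyl ether should survive.

Step 14
Reactants: 14 alkyne; 20 acid chloride
Product: 21 methyl (2E,4S,9R,10R)-4-(tert-butyldimethylsilyloxy)-3-(Cb-methyl)-9-methyl-8-oxo-10-(triethylsilyloxy)undec-2-en-6-ynoate
Conditions: PdCl2(PPh3)2 (2 mol %), CuI (4 mol %), Et3N (1.2 equiv), THF, rt
Reagents that add atoms: none
Why: acyl Sonogashira coupling of acid chloride and terminal alkyne; the mild amine conditions tolerate the enoate, both silyl ethers and the isopropenyl group.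

Step 15
Reactants: 21 ynone
Product: 23 methyl (2E,4S)-4-(tert-butyldimethylsilyloxy)-3-(Cb-methyl)-5-[(2R,3R)-2,3-dimethyl-4-oxo-3,4-dihydro-2H-pyran-6-yl]pent-2-enoate, via β-hydroxy ynone 22 (not isolated)
Conditions: PPTS, MeOH, 0 °C to rt; then AgOTf (10 mol %), CH2Cl2, rt
Reagents that add atoms: none
Why: selective acidic methanolysis of the triethylsilyl ether, then silver-catalysed 6-endo-dig oxa-Michael cyclisation of the β-hydroxy ynone closes ring B; its C3 is epimerisable but trans-2,3-dimethyl is the favoured arrangement.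

Step 16
Reactants: 23 dihydropyranone
Product: 24 the 5-iodo derivative of 23 (iodine on the ring-B carbon that becomes C5 of ring A)
Conditions: I2 (2 equiv), pyridine, CH2Cl2, 0 °C to rt, dark
Reagents that add atoms: iodine, II
Why: electrophilic α-iodination of the vinylogous ester at its enol-ether carbon; the isolated isopropenyl group and the electron-poor enoate should not react.

Step 17
Reactants: 24 iodide
Product: 25 methyl (2E,4S)-4-(tert-butyldimethylsilyloxy)-3-(Cb-methyl)-5-[(2R,3R)-5-formyl-2,3-dimethyl-4-oxo-3,4-dihydro-2H-pyran-6-yl]pent-2-enoate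
Conditions: Pd(PPh3)4 (5 mol %), CO (3 atm), Bu3SnH (1.1 equiv, slow addition), toluene, 50 °C
Reagents that add atoms: carbon monoxide, [C-]#[O+]
Why: palladium-catalysed reductive carbonylation (formylation) of the vinyl iodide by oxidative addition, CO insertion and hydride transfer from tin; slow hydride addition favours CO insertion over deiodination.

Step 18
Reactants: 25 formyl enoate
Product: 26 methyl 2-[(2R,3R,6R,7S)-7-(tert-butyldimethylsilyloxy)-6-(Cb-methyl)-2,3-dimethyl-4,5-dioxo-3,4,5,6,7,8-hexahydro-2H-chromen-6-yl]acetate (chromene C6 = ring-A C1, C7 = C2, C5 = C6)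
Conditions: chiral aminoindanol-derived N-C6F5 triazolium tetrafluoroborate (20 mol %), iPr2NEt (20 mol %), toluene, 23 °C
Reagents that add atoms: none
Why: Proposed new method: the free carbene adds to the C5 formyl group of 25, proton transfer gives the enaminol (Breslow intermediate, acyl-anion equivalent at C6), this adds to C1, the β-carbon of the tethered (E)-enoate, and after protonation at the ester α-carbon the carbene is expelled to leave the C6 ketone; the closest known reaction type is the triazolium-catalysed asymmetric intramolecular Stetter reaction onto β,β-disubstituted Michael acceptors that forms quaternary centres, extended here to a vinylogous-formate aldehyde on a dihydropyranone. Ring A closes in a 6-exo-trig mode, the ring-B double bond holding aldehyde and tether cis as an ortho-disubstituted arene does in the known cases. The new stereocentre C1 is set only by the face of the geometrically pure enoate that the chiral enaminol attacks; the aminoindanol backbone of the catalyst controls this face and the (S)-C2 silyloxy group is expected to reinforce it. The step needs conjugate addition at C1 to win over base-induced loss of silanol across C2–C3 and over aldehyde dimerisation; the formyl group has no α-hydrogen, the ester alone activates C1, and a weak amine base in toluene should leave the C3 methylene untouched.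

Step 19
Reactants: 26 Stetter product
Product: 27 the C2 alcohol (26 with OH in place of the silyloxy group; chromene 6R,7S)
Conditions: HF·pyridine, pyridine, THF, 0 °C to rt
Reagents that add atoms: none
Why: fluoride cleavage of the silyl ether under buffered, weakly acidic conditions, which avoid retro-aldol cleavage of the β-hydroxy ketone.

Step 20
Reactants: 27 alcohol
Product: 28 ring-A triketone ester (C2 ketone; drawn as the enol with C3–H and C6–OH; C1 bears CH2CO2Me and Cb-methyl; ring B unchanged)
Conditions: Dess–Martin periodinane (1.2 equiv), NaHCO3, CH2Cl2, 0 °C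
Reagents that add atoms: none
Why: Dess–Martin oxidation of the secondary alcohol gives the C2 ketone, which enolises into the cross-conjugated vinylogous acid of ring A; a small excess of oxidant limits hydroxylation at C3.

Step 21
Reactants: 28 triketone ester
Product: 30 ring-A triketone aldehyde (C1 bears CH2CHO), via sodium enolate 29 (not isolated)
Conditions: NaH (1.05 equiv), THF, 0 °C; iBu2AlH (1.3 equiv), THF/toluene, −78 °C; aq. potassium sodium tartrate, then dilute HCl
Reagents that add atoms: none
Why: partial reduction of the methyl ester by iBu2AlH through the tetrahedral aluminium acetal, stable at −78 °C, while the three ring carbonyls are masked in situ as the delocalised sodium enolate (enolate protection).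

Step 22
Reactants: 30 triketone aldehyde
Product: 32 prenylated ring-A triketone (C1 bears prenyl and Cb-methyl; C3–H), via aldehyde sodium enolate 31 (not isolated)
Conditions: NaH (1.0 equiv), THF, 0 °C; Ph3P=CMe2 [from iPrPPh3I, KN(SiMe3)2], THF, −78 to 0 °C; AcOH
Reagents that add atoms: isopropyltriphenylphosphonium iodide, CC(C)[P+](c1ccccc1)(c1ccccc1)c1ccccc1.[I-]
Why: Wittig olefination of the aldehyde with isopropylidenetriphenylphosphorane installs the prenyl group; the enolate-masked ring carbonyls should not react with the ylide.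

Step 23
Reactants: 32 prenylated triketone; 33 3-phenylprop-2-ynal
Product: 34 enol lactone (ring D: C3–CH(Ph)–CH2–C(=O)–O–C2; benzylic carbon S)
Conditions: chiral aminoindanol-derived N-mesityl triazolium chloride (10 mol %), toluene, 40 °C
Reagents that add atoms: 3-phenylprop-2-ynal (33), O=CC#Cc1ccccc1
Why: carbene-catalysed redox annulation of an ynal with a stable enol (α,β-unsaturated acyl azolium, Claisen-type C–C bond formation at C3, lactonisation by the C2 oxygen); the chiral triazolium sets the benzylic centre as (S), and C3 is the only free nucleophilic carbon.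

Step 24
Reactants: 34 enol lactone
Product: 35 target CNP0103716.3
Conditions: LiOH, THF/H2O, 0 °C; then 1 M HCl to pH 3, 0 °C
Reagents that add atoms: lithium hydroxide, [Li+].[OH-]
Why: saponification of the enol lactone frees the carboxylic acid and the C2 carbonyl; cold, brief treatment should avoid retro-Michael loss of the side chain, and mild acidification should avoid relactonisation.

**Compound list**

1 | (−)-α-pinene, (1S,5S)-2,6,6-trimethylbicyclo[3.1.1]hept-2-ene | CC1=CC[C@H]2C[C@@H]1C2(C)C | starting material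
2 | cis-pinonic acid, 2-[(1R,3R)-3-acetyl-2,2-dimethylcyclobutyl]acetic acid | CC(=O)[C@@H]1C[C@H](CC(=O)O)C1(C)C | intermediate
3 | methyl 2-[(1R,3R)-3-acetyl-2,2-dimethylcyclobutyl]acetate | CC(=O)[C@@H]1C[C@H](CC(=O)OC)C1(C)C | intermediate
4 | methyl 2-[(1R,3S)-2,2-dimethyl-3-(prop-1-en-2-yl)cyclobutyl]acetate | C=C(C)[C@@H]1C[C@H](CC(=O)OC)C1(C)C | intermediate
5 | methyl 2,2-dimethoxyacetate | COC(OC)C(=O)OC | starting material
6 | lithium enolate of 4 | C=C(C)[C@@H]1C[C@H](C=C(OC)O[Li])C1(C)C | intermediate
7 | methyl 2-[(1R,3S)-2,2-dimethyl-3-(prop-1-en-2-yl)cyclobutyl]-4,4-dimethoxy-3-oxobutanoate (C2 epimers) | C=C(C)[C@@H]1C[C@H](C(C(=O)OC)C(=O)C(OC)OC)C1(C)C | intermediate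
8 | 1-[(1R,3S)-2,2-dimethyl-3-(prop-1-en-2-yl)cyclobutyl]-3,3-dimethoxypropan-2-one | C=C(C)[C@@H]1C[C@H](CC(=O)C(OC)OC)C1(C)C | intermediate
9 | trimethyl phosphonoacetate | COC(=O)CP(=O)(OC)OC | starting material
10 | methyl (2E)-3-{[(1R,3S)-2,2-dimethyl-3-(prop-1-en-2-yl)cyclobutyl]methyl}-4,4-dimethoxybut-2-enoate | C=C(C)[C@@H]1C[C@H](C/C(=C\C(=O)OC)C(OC)OC)C1(C)C | intermediate
11 | methyl (2E)-3-{[(1R,3S)-2,2-dimethyl-3-(prop-1-en-2-yl)cyclobutyl]methyl}-4-oxobut-2-enoate | C=C(C)[C@@H]1C[C@H](C/C(=C\C(=O)OC)C=O)C1(C)C | intermediate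
12 | allenylboronic acid pinacol ester | C=C=CB1OC(C)(C)C(C)(C)O1 | starting material
13 | methyl (2E,4S)-3-(Cb-methyl)-4-hydroxyhept-2-en-6-ynoate | C=C(C)[C@@H]1C[C@H](C/C(=C\C(=O)OC)[C@@H](O)CC#C)C1(C)C | intermediate
14 | methyl (2E,4S)-4-(tert-butyldimethylsilyloxy)-3-(Cb-methyl)hept-2-en-6-ynoate | C=C(C)[C@@H]1C[C@H](C/C(=C\C(=O)OC)[C@@H](O[Si](C)(C)C(C)(C)C)CC#C)C1(C)C | intermediate
15 | methyl (R)-3-hydroxybutanoate | C[C@@H](O)CC(=O)OC | starting material
16 | dilithium alkoxide enolate of 15 | C[C@@H](O[Li])C=C(OC)O[Li] | intermediate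
17 | methyl (2R,3R)-3-hydroxy-2-methylbutanoate | C[C@@H](O)[C@@H](C)C(=O)OC | intermediate
18 | (2R,3R)-3-hydroxy-2-methylbutanoic acid | C[C@@H](O)[C@@H](C)C(=O)O | intermediate
19 | triethylsilyl (2R,3R)-2-methyl-3-(triethylsilyloxy)butanoate | C[C@@H](O[Si](CC)(CC)CC)[C@@H](C)C(=O)O[Si](CC)(CC)CC | intermediate
20 | (2R,3R)-2-methyl-3-(triethylsilyloxy)butanoyl chloride | C[C@@H](O[Si](CC)(CC)CC)[C@@H](C)C(=O)Cl | intermediate
21 | methyl (2E,4S,9R,10R)-4-(tert-butyldimethylsilyloxy)-3-(Cb-methyl)-9-methyl-8-oxo-10-(triethylsilyloxy)undec-2-en-6-ynoate | C=C(C)[C@@H]1C[C@H](C/C(=C\C(=O)OC)[C@@H](O[Si](C)(C)C(C)(C)C)CC#CC(=O)[C@H](C)[C@@H](C)O[Si](CC)(CC)CC)C1(C)C | intermediate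
22 | 10-hydroxy analogue of 21 (β-hydroxy ynone) | C=C(C)[C@@H]1C[C@H](C/C(=C\C(=O)OC)[C@@H](O[Si](C)(C)C(C)(C)C)CC#CC(=O)[C@H](C)[C@@H](C)O)C1(C)C | intermediate
23 | methyl (2E,4S)-4-(tert-butyldimethylsilyloxy)-3-(Cb-methyl)-5-[(2R,3R)-2,3-dimethyl-4-oxo-3,4-dihydro-2H-pyran-6-yl]pent-2-enoate | C=C(C)[C@@H]1C[C@H](C/C(=C\C(=O)OC)[C@@H](O[Si](C)(C)C(C)(C)C)CC2=CC(=O)[C@H](C)[C@@H](C)O2)C1(C)C | intermediate
24 | 5-iodo derivative of 23 | C=C(C)[C@@H]1C[C@H](C/C(=C\C(=O)OC)[C@@H](O[Si](C)(C)C(C)(C)C)CC2=C(I)C(=O)[C@H](C)[C@@H](C)O2)C1(C)C | intermediate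
25 | 5-formyl derivative of 23 (Stetter precursor) | O=CC1=C(C[C@H](O[Si](C)(C)C(C)(C)C)/C(C[C@H]2C[C@@H](C(C)=C)C2(C)C)=C/C(=O)OC)O[C@H](C)[C@@H](C)C1=O | intermediate
26 | methyl 2-[(2R,3R,6R,7S)-7-(tert-butyldimethylsilyloxy)-6-(Cb-methyl)-2,3-dimethyl-4,5-dioxo-3,4,5,6,7,8-hexahydro-2H-chromen-6-yl]acetate | C=C(C)[C@@H]1C[C@H](C[C@]2(CC(=O)OC)C(=O)C3=C(C[C@@H]2O[Si](C)(C)C(C)(C)C)O[C@H](C)[C@@H](C)C3=O)C1(C)C | intermediate
27 | 7-hydroxy analogue of 26 (C2 alcohol) | C=C(C)[C@@H]1C[C@H](C[C@]2(CC(=O)OC)C(=O)C3=C(C[C@@H]2O)O[C@H](C)[C@@H](C)C3=O)C1(C)C | intermediate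
28 | ring-A triketone with CH2CO2Me on C1 (enol tautomer) | C=C(C)[C@@H]1C[C@H](C[C@@]2(CC(=O)OC)C(=O)C=C3O[C@H](C)[C@@H](C)C(=O)C3=C2O)C1(C)C | intermediate
29 | sodium enolate of 28 | C=C(C)[C@@H]1C[C@H](C[C@@]2(CC(=O)OC)C(=O)C=C3O[C@H](C)[C@@H](C)C(=O)C3=C2[O-])C1(C)C.[Na+] | intermediate
30 | ring-A triketone with CH2CHO on C1 (enol tautomer) | C=C(C)[C@@H]1C[C@H](C[C@@]2(CC=O)C(=O)C=C3O[C@H](C)[C@@H](C)C(=O)C3=C2O)C1(C)C | intermediate
31 | sodium enolate of 30 | C=C(C)[C@@H]1C[C@H](C[C@@]2(CC=O)C(=O)C=C3O[C@H](C)[C@@H](C)C(=O)C3=C2[O-])C1(C)C.[Na+] | intermediate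
32 | ring-A triketone with prenyl on C1 and H on C3 (enol tautomer) | C=C(C)[C@@H]1C[C@H](C[C@@]2(CC=C(C)C)C(=O)C=C3O[C@H](C)[C@@H](C)C(=O)C3=C2O)C1(C)C | intermediate
33 | 3-phenylprop-2-ynal | O=CC#Cc1ccccc1 | starting material
34 | enol lactone, ring D fused across C2–O and C3, (S)-phenyl-bearing carbon | C=C(C)[C@@H]1C[C@H](C[C@@]2(CC=C(C)C)C3=C([C@H](c4ccccc4)CC(=O)O3)C5=C(C(=O)[C@H](C)[C@@H](C)O5)C2=O)C1(C)C | intermediate
35 | CNP0103716.3, (3S)-3-phenyl-3-(ring-A C3)propanoic acid with prenyl and Cb-methyl on C1 and (2R,3R)-dimethyl ring B | C=C(C)[C@@H]1C[C@H](C[C@@]2(CC=C(C)C)C(=O)C([C@@H](CC(=O)O)c3ccccc3)=C3O[C@H](C)[C@@H](C)C(=O)C3=C2O)C1(C)C | target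

**Step count and risks**

Total steps: 24. Longest linear sequence: 20 (steps 1–9 and 14–24).

Step 18 (key step). What may go wrong: the carbene acts as a base, so that silanol is lost across C2–C3; or the enaminol adds too slowly to the hindered β,β-disubstituted enoate; or the face of attack at C1 is poorly controlled. Fallback by known radical chemistry, setting out from 25: Pinnick oxidation (NaClO2, NaH2PO4, 2-methylbut-2-ene, tBuOH/H2O) would give the pyranone carboxylic acid F1. N-(Phenylseleno)phthalimide and Bu3P would convert it into the Se-phenyl selenoester F2. Bu3SnH and AIBN in benzene at 80 °C would generate the acyl radical, which closes 6-exo-trig onto C1 of the enoate and after hydrogen transfer gives the bicyclic ketone; C1 epimers would be separated. The route is rejoined at 26.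

Step 21. What may go wrong: hydride is delivered to the enolate-masked ring carbonyls, the ester is reduced past the aldehyde stage, or the aldehyde closes onto the neighbouring enol. Fallback with a changed order and a different reduction, setting out from 26: Me3SnOH (ClCH2CH2Cl, 80 °C) would cleave the methyl ester to the carboxylic acid F3. EtSH, EDC·HCl and DMAP would give the S-ethyl thioester F4. Fukuyama reduction (Et3SiH, palladium on carbon, acetone) would give the aldehyde F5 without touching the ketones. Wittig reaction with Ph3P=CMe2 would give the prenyl silyl ether F6. HF·pyridine would give the C2 alcohol F7, and Dess–Martin oxidation would give the prenylated triketone. The route is rejoined at 32.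

Step 17. What may go wrong: hydride transfer to the vinylpalladium iodide outruns CO insertion, so the iodide is simply reduced back to 23, or the tin hydride reduces the enoate. Fallback by C–C coupling and oxidation, setting out from 24: Stille coupling with (tributylstannyl)methanol (Pd(PPh3)4, dioxane, 90 °C) would give the 5-hydroxymethyl pyranone F8, and MnO2 in CH2Cl2 would oxidise it to the aldehyde. The route is rejoined at 25.

**Further compounds**

F1 | step 18 | pyranone-5-carboxylic acid from 25 | OC(=O)C1=C(C[C@H](O[Si](C)(C)C(C)(C)C)/C(C[C@H]2C[C@@H](C(C)=C)C2(C)C)=C/C(=O)OC)O[C@H](C)[C@@H](C)C1=O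
F2 | step 18 | Se-phenyl selenoester of F1 | O=C([Se]c3ccccc3)C1=C(C[C@H](O[Si](C)(C)C(C)(C)C)/C(C[C@H]2C[C@@H](C(C)=C)C2(C)C)=C/C(=O)OC)O[C@H](C)[C@@H](C)C1=O
F3 | step 21 | carboxylic acid from 26 (CH2CO2H on C1) | C=C(C)[C@@H]1C[C@H](C[C@]2(CC(=O)O)C(=O)C3=C(C[C@@H]2O[Si](C)(C)C(C)(C)C)O[C@H](C)[C@@H](C)C3=O)C1(C)C
F4 | step 21 | S-ethyl thioester of F3 | C=C(C)[C@@H]1C[C@H](C[C@]2(CC(=O)SCC)C(=O)C3=C(C[C@@H]2O[Si](C)(C)C(C)(C)C)O[C@H](C)[C@@H](C)C3=O)C1(C)C
F5 | step 21 | aldehyde from F4 (CH2CHO on C1, C2 silyl ether) | C=C(C)[C@@H]1C[C@H](C[C@]2(CC=O)C(=O)C3=C(C[C@@H]2O[Si](C)(C)C(C)(C)C)O[C@H](C)[C@@H](C)C3=O)C1(C)C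
F6 | step 21 | prenyl compound from F5 (C2 silyl ether) | C=C(C)[C@@H]1C[C@H](C[C@]2(CC=C(C)C)C(=O)C3=C(C[C@@H]2O[Si](C)(C)C(C)(C)C)O[C@H](C)[C@@H](C)C3=O)C1(C)C
F7 | step 21 | C2 alcohol from F6 | C=C(C)[C@@H]1C[C@H](C[C@]2(CC=C(C)C)C(=O)C3=C(C[C@@H]2O)O[C@H](C)[C@@H](C)C3=O)C1(C)C
F8 | step 17 | 5-hydroxymethyl pyranone from 24 | C=C(C)[C@@H]1C[C@H](C/C(=C\C(=O)OC)[C@@H](O[Si](C)(C)C(C)(C)C)CC2=C(CO)C(=O)[C@H](C)[C@@H](C)O2)C1(C)C
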